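3 numbers are asked of this flask, each the starting material left at one time.

all flasks: starting material 0.020 M
- zeta: coupling partner 0.040 M; catalyst 0.25 mM; run made earlier
- alpha: coupling partner 0.040 M; catalyst 1 mM; run made earlier
- flask: coupling partner 0.0400 M; catalyst 0.50 mM; time 40 h

| run | time / h | starting material / % | target / % |
|---|---|---|---|
| zeta | 2.00 | 99 | 3 |
| zeta | 6.00 | 90 | 2 |
| zeta | 12.0 | 80 | 0 |
| zeta | 15.0 | 80 | 0 |
| zeta | 25.0 | 71 | 7 |
| alpha | 5.00 | 74 | 2 |
| alpha | 10.0 | 56 | 10 |
| alpha | 15.0 | 44 | 20 |
| alpha | 20.0 | 32 | 28 |
| alpha | 25.0 | 19 | 41 |

(each reading ± 2 percentage points)

* amount of starting material in percent of the starting material charged, at 8.0 h, 20 h and 40 h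

- percentages count the starting material that a species holds: one side product or self-condensation product counts as two
- the analysis behind the earlier runs scatters by 2 percentage points, standard deviation
- steps thought possible: starting material + catalyst -> catalyst + intermediate; coupling partner + catalyst + intermediate -> catalyst + target; starting material + intermediate -> side product; 2 starting material -> self-condensation product

The zeta run, the alpha run and the flask share c(starting material) and c(coupling partner), and they differ in c(catalyst). In the first proposed step the catalyst comes back unchanged. If that step carries the loss, starting material decays exponentially (pseudo-first-order), with a half-life that scales as one over c(catalyst).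

The tables test this. In the alpha run, 56% stands at 10.0 h. An exponential repeats that factor over the next 10.0 h, which gives 31.4%, and 32% is read at 20.0 h.

The alpha reading at 20.0 h then gives 12.2 mM·h for the half-dose, the product of c(catalyst) and time that halves the starting material. The zeta reading at 25.0 h, with a quarter of the alpha catalyst, gives 12.6 mM·h, close to it. Both values carry the scatter of 2 percentage points.

In the flask, 0.50 mM turns the half-dose into a half-life of 24.3 h. The asked times are then 0.329, 0.823 and 1.65 half-lives, so this reckoning commits to 79.6%, 56.6% and 32.0%. The flask at 20 h has the catalyst-time of the alpha run at 10.0 h, and that separate reading is 56%.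

The forecast gives 79%, 55% and 29%, lower than this reckoning, and it shades its later values down on the ground that the “late alpha points hint at slight acceleration”.

The flask gives 79.4%, 55.7% and 30.7%.

    starting material + catalyst → catalyst + intermediate (k = 57.0 M⁻¹ h⁻¹)
    coupling partner + catalyst + intermediate → catalyst + target (k = 1500 M⁻² h⁻¹)
    starting material + intermediate → side product (k = 0.180 M⁻¹ h⁻¹)
    2 starting material → self-condensation product (k = 0.00110 M⁻¹ h⁻¹)

At 40.0 h, the side-product step alone stands for a half-life of starting material of 23 d, far longer than the 40 h of the run. The half-dose goes on counting in this flask: 80.0 h is 3.29 half-lives, which gives 10.2%. The flask then holds 9.39% of its starting material.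

(The earlier runs and the new flask were generated by integration for substances that don't exist; noise was put on by code.)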